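The oxepane (ring B) is read as a carvone ring with one oxygen inserted: the ring carbons of (R)-carvone become C2–C7, its enone alkene the C3–C4 epoxide, its carbonyl carbon the enol-ether carbon C2 and its isopropenyl group the gem-dimethyl carbon C11. Everything rests on closing the bromocyclohexane (ring A) between C11 and the future bromine-bearing C10. The key step exploits the quaternary C11 lying between C10 and ring-fusion C6: iron-hydride hydrogen-atom transfer turns the isopropenyl group into the tertiary C11 radical, which adds to a nitrile carbon (C10) and gives the trans-fused C10 ketone in one operation. Its precursor is 6-methylcarvone epoxide cyanoethylated at the α′-carbon.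

Key step: step 4

Numbering used throughout: C1 bromomethylene carbon, C2 enol-ether carbon, C3 (methyl-bearing) and C4 oxirane carbons, C5 CH2, C6 ring-fusion CH, C7 oxygen-bearing methyl carbon, C8 and C9 CH2, C10 CHBr, C11 CMe2. Ring A is the cyclohexane C6–C11 and ring B the oxepane O/C2–C7. Carvone C1–C6 correspond to C2–C7. β is the face of the C7 methyl group, α the opposite face.

Remark: the target is taken as drawn, (3R,4R,6S,7S,10S) with the (E)-bromomethylene group (bromine trans to the ring oxygen); this requires (R)-(−)-carvone.

Step 1
Reactants: 1 (R)-(−)-carvone
Product: 3 6-methylcarvone (methyl trans to isopropenyl as the expected major C7 epimer), via lithium dienolate 2 (not isolated)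
Conditions: LiN(i-Pr)2 (LDA), THF, −78 °C; then MeI, −78 → 0 °C
Reagents that add atoms: iodomethane, CI
Why: kinetic deprotonation at the α′-CH2 gives the cross-conjugated lithium dienolate, which is C-methylated (enolate alkylation) mainly anti to the isopropenyl group; the new C7 centre is re-enolised in step 3, so both epimers can be used.

Step 2
Reactants: 3 6-methylcarvone
Product: 4 6-methylcarvone 3α,4α-epoxide (oxirane oxygen trans to isopropenyl)
Conditions: 30% aq. H2O2, NaOH (cat.), MeOH, 0 °C
Reagents that add atoms: hydrogen peroxide, OO
Why: Weitz–Scheffer nucleophilic epoxidation touches only the enone; hydroperoxide should add axially to C4 on the face anti to the isopropenyl group, as with carvone itself, which sets C3 and C4 with the oxygen on the α face.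

Step 3
Reactants: 4 6-methylcarvone epoxide, 5 acrylonitrile
Product: 6 epoxy keto nitrile (C7 carries methyl cis and 2-cyanoethyl trans to the isopropenyl group)
Conditions: KOt-Bu (cat.), t-BuOH/THF, 0 °C → rt
Reagents that add atoms: none
Why: base-catalysed cyanoethylation (Michael addition) at the only enolisable carbon; the acceptor should approach the enolate face anti to the adjacent pseudoaxial isopropenyl group, which sets the quaternary C7 centre, and with the enone masked as the epoxide no second Michael addition is possible.

Step 4
Reactants: 6 epoxy keto nitrile
Product: 8 trans-fused epoxy diketone (C2 and C10 ketones, 7β-methyl, 6α-H, 3α,4α-epoxide), via ketimine 7 (not isolated)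
Conditions: Fe(acac)3 (cat.), PhSiH3, EtOH, 60 °C, Ar; then aq. AcOH/THF, rt
Reagents that add atoms: water, O
Why: Fe(acac)3 and PhSiH3 in EtOH generate an iron hydride that transfers a hydrogen atom to the terminal CH2 of the isopropenyl group (Markovnikov metal-hydride hydrogen-atom transfer), and the resulting tertiary C11 radical adds to the nitrile carbon C10; the iminyl radical is reduced to ketimine 7, which aqueous acid hydrolyses to the C10 ketone. The closest known reaction type is the iron-hydride HAT-initiated reductive cyclisation of alkene-tethered nitriles to cyclic ketones, the nitrile counterpart of HAT alkene–carbonyl couplings. Ring A is closed in the 6-exo-dig mode through a chair-like transition state. No new stereocentre remains in 8 (C11 carries two methyls, C10 is a carbonyl); the trans ring fusion is already set in step 3, because the isopropenyl group on C6 and the cyanoethyl chain on C7 are trans and can only be bridged diequatorially. The step needs the radical to cyclise faster than it is reduced to an isopropyl group; the quaternary C7 (Thorpe–Ingold effect), the rigid epoxycyclohexanone and the absence of any other acceptor should secure this, since the enone is masked as the epoxide and attack on the C2 ketone would need a four-membered ring. Exclusion of oxygen suppresses Mukaiyama-type hydration of the radical.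

Step 5
Reactants: 8 epoxy diketone
Product: 9 10α-alcohol (axial hydroxyl at C10, C2 ketone retained)
Conditions: LiBH(s-Bu)3 (L-Selectride), THF, −78 °C; then H2O
Reagents that add atoms: none
Why: bulky trialkylborohydride reduction should deliver hydride to the C10 ketone along the equatorial trajectory (the axial path is blocked for a bulky hydride by the syn-axial C6–H and C8–H), giving the axial 10α-alcohol, while the C2 ketone, flanked by two fully substituted carbons, is left untouched.

Step 6
Reactants: 9 10α-alcohol
Product: 10 10β-bromo epoxy ketone (equatorial bromide)
Conditions: PPh3, CBr4, CH2Cl2, 0 °C → rt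
Reagents that add atoms: carbon tetrabromide, BrC(Br)(Br)Br
Why: Appel reaction; the alkoxyphosphonium of the axial alcohol should be displaced by bromide in an SN2 step along the equatorial direction, inverting C10 to the equatorial 10β-bromide of the target.

Step 7
Reactants: 10 bromo epoxy ketone
Product: 11 epoxy ε-lactone (oxygen inserted between C7 and C2)
Conditions: mCPBA, NaHCO3, CH2Cl2, rt → 40 °C
Reagents that add atoms: mCPBA, OOC(=O)c1cccc(Cl)c1
Why: Baeyer–Villiger oxidation; in the Criegee intermediate the electron-rich tertiary alkyl carbon C7 should migrate in preference to the electron-poor oxiranyl carbon C3, and with retention, so the carvone ring expands to the oxepanone (ring B) without touching a stereocentre.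

Step 8
Reactants: 11 epoxy lactone
Product: 12 2-methylene oxepane (exocyclic enol ether, C1 = CH2)
Conditions: Cp2TiMe2, toluene, 70 °C, dark
Reagents that add atoms: Cp2TiMe2 (dimethyltitanocene), C[Ti](C)(C1C=CC=C1)C1C=CC=C1
Why: Petasis methylenation; Cp2Ti=CH2 formed by thermolysis should convert the hindered, non-enolisable lactone carbonyl into the enol ether by [2+2] cycloaddition and cycloreversion under neutral conditions that the oxirane and the alkyl bromide tolerate.

Step 9
Reactants: 12 methylene enol ether
Product: 14 dibromomethylene enol ether, via monobromo enol ether 13 (not isolated)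
Conditions: Br2 (1 equiv), CH2Cl2, −78 °C, then DBU, −78 → 0 °C; the same cycle once more in the same flask
Reagents that add atoms: bromine, BrBr
Why: bromination–dehydrobromination of an enol ether, run twice; bromine adds at C1 through the oxocarbenium ion stabilised by the ring oxygen and DBU removes a C1 proton (C3 has none, so the alkene can only re-form exocyclic), giving first 13 and then the geometry-free dibromide 14, so the first bromination need not be stereoselective.

Step 10
Reactants: 14 dibromomethylene enol ether
Product: 15 target CNP0375295.1
Conditions: Pd(PPh3)4 (cat.), Bu3SnH (1.05 equiv), toluene, rt, dark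
Reagents that add atoms: none
Why: palladium-catalysed tin hydride hydrogenolysis of a 1,1-dibromoalkene; zerovalent palladium should insert into the less hindered C–Br bond (cis to the ring oxygen, trans to the fully substituted C3) and hydride replaces it with retention, leaving bromine trans to oxygen, the (E) geometry, while the secondary alkyl bromide does not react without a radical initiator.

Compound list
1 | (R)-(−)-carvone, (5R)-2-methyl-5-(prop-1-en-2-yl)cyclohex-2-en-1-one | CC1=CC[C@H](CC1=O)C(C)=C | starting material
2 | lithium cross-conjugated dienolate of carvone (α′-enolate, not isolated) | [Li]OC1=C[C@@H](CC=C1C)C(C)=C | intermediate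
3 | 6-methylcarvone, (5R,6S)-2,6-dimethyl-5-(prop-1-en-2-yl)cyclohex-2-en-1-one (methyl trans to isopropenyl; major epimer drawn, both epimers serve) | C[C@@H]1C(=O)C(C)=CC[C@H]1C(C)=C | intermediate
4 | 6-methylcarvone 3α,4α-epoxide (oxirane oxygen trans to isopropenyl; C7 epimers as in 3) | C[C@@H]1C(=O)[C@]2(C)O[C@@H]2C[C@H]1C(C)=C | intermediate
5 | acrylonitrile | C=CC#N | starting material
6 | epoxy keto nitrile: the epoxycyclohexanone of 4 with methyl (cis to isopropenyl) and 2-cyanoethyl (trans to isopropenyl) on C7 | N#CCC[C@]1(C)C(=O)[C@]2(C)O[C@@H]2C[C@H]1C(C)=C | intermediate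
7 | C10 ketimine of the trans-fused epoxy decalinone (not isolated) | CC1(C)C(=N)CC[C@]2(C)C(=O)[C@]3(C)O[C@@H]3C[C@@H]12 | intermediate
8 | trans-fused epoxy decalin-2,10-dione (7β-methyl, 6α-H, 3α,4α-epoxide, 11,11-dimethyl) | CC1(C)C(=O)CC[C@]2(C)C(=O)[C@]3(C)O[C@@H]3C[C@@H]12 | intermediate
9 | 10α-hydroxy (axial) epoxy decalin-2-one | CC1(C)[C@H](O)CC[C@]2(C)C(=O)[C@]3(C)O[C@@H]3C[C@@H]12 | intermediate
10 | 10β-bromo (equatorial) epoxy decalin-2-one | CC1(C)[C@@H](Br)CC[C@]2(C)C(=O)[C@]3(C)O[C@@H]3C[C@@H]12 | intermediate
11 | epoxy ε-lactone (oxepan-2-one trans-fused to the bromocyclohexane) | CC1(C)[C@@H](Br)CC[C@]2(C)OC(=O)[C@]3(C)O[C@@H]3C[C@@H]12 | intermediate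
12 | 2-methylene oxepane (exocyclic enol ether) | CC1(C)[C@@H](Br)CC[C@]2(C)OC(=C)[C@]3(C)O[C@@H]3C[C@@H]12 | intermediate
13 | monobromomethylene enol ether (not isolated; Z isomer with bromine cis to the ring oxygen drawn as the expected major isomer) | CC1(C)[C@@H](Br)CC[C@]2(C)O/C(=C\Br)[C@]3(C)O[C@@H]3C[C@@H]12 | intermediate
14 | dibromomethylene enol ether | CC1(C)[C@@H](Br)CC[C@]2(C)OC(=C(Br)Br)[C@]3(C)O[C@@H]3C[C@@H]12 | intermediate
15 | CNP0375295.1, (3R,4R,6S,7S,10S)-(E)-bromomethylene epoxy oxepane | CC1(C)[C@@H](Br)CC[C@]2(C)O/C(=C/Br)[C@]3(C)O[C@@H]3C[C@@H]12 | target

Total step count: 10. Longest linear sequence: 10 steps, from (R)-(−)-carvone.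

Steps most likely to fail

Step 4 (key step). The attack of the hindered tertiary radical on the nitrile is slow, so reduction of the radical before cyclisation (net hydrogenation of the isopropenyl group) may win, or the hindered ketimine may resist hydrolysis. The fallback sets out from 4 and returns at 8, and replaces the nitrile by the much more reactive aldehyde acceptor. Compound 4 is deprotonated with LiN(i-Pr)2 in THF at −78 °C to the lithium enolate F1, which is alkylated with allyl bromide anti to the isopropenyl group to give the allyl epoxy ketone F2. The monosubstituted alkene is oxidised selectively by nitrite-modified anti-Markovnikov Wacker oxidation (PdCl2(PhCN)2, CuCl2, AgNO2, O2, t-BuOH/MeNO2) to the epoxy keto aldehyde F3. The same iron-hydride HAT cyclisation (Fe(acac)3, PhSiH3, EtOH), now onto the aldehyde carbon, should give the C10 carbinol F4 as an epimer mixture, and Dess–Martin periodinane oxidises it to diketone 8.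

Step 6. The axial oxyphosphonium next to the quaternary C11 may ionise (elimination towards C9, 1,2-methyl shift) instead of undergoing SN2 displacement, or bromide may open the oxirane. The fallback sets out from 9 and returns at 10. Alcohol 9 is converted with ClCH2SO2Cl and pyridine at 0 °C into the chloromethanesulfonate F5, an isolable leaving group that does not ionise readily, and this is displaced with LiBr in DMF at 40–60 °C (SN2, inversion) to give 10.

Step 10. Discrimination between the two C–Br bonds may be poor, both may be reduced, or zerovalent palladium may ionise the vinyl oxirane. The fallback sets out from 14 and returns at 15 and uses halogen–metal exchange instead of palladium. Treatment of 14 with n-BuLi (1 equiv) in THF/Et2O at −100 °C should exchange the bromine cis to the ring oxygen (less hindered, lithium coordinated by oxygen) to give the α-bromo vinyllithium F6, which is protonated with MeOH at −100 °C with retention to give 15.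

Further compounds
F1 | step 4 | lithium enolate of 4 | CC1=C(O[Li])[C@]2(C)O[C@@H]2C[C@H]1C(C)=C
F2 | step 4 | allyl epoxy ketone (allyl trans, methyl cis to isopropenyl) | C=CC[C@]1(C)C(=O)[C@]2(C)O[C@@H]2C[C@H]1C(C)=C
F3 | step 4 | epoxy keto aldehyde | O=CCC[C@]1(C)C(=O)[C@]2(C)O[C@@H]2C[C@H]1C(C)=C
F4 | step 4 | C10 carbinol of the trans-fused epoxy decalinone (C10 epimer mixture) | CC1(C)C(O)CC[C@]2(C)C(=O)[C@]3(C)O[C@@H]3C[C@@H]12
F5 | step 6 | 10α-chloromethanesulfonate | CC1(C)[C@H](OS(=O)(=O)CCl)CC[C@]2(C)C(=O)[C@]3(C)O[C@@H]3C[C@@H]12
F6 | step 10 | α-bromo vinyllithium (lithium cis to the ring oxygen) | CC1(C)[C@@H](Br)CC[C@]2(C)O/C(=C(/Br)[Li])[C@]3(C)O[C@@H]3C[C@@H]12
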